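**Retrosynthetic overview**
1. The target (28) comes from 27 in one palladium/formate operation that frees both phenols and removes a temporary chlorine at C5.
2. Ring C of 27 is cut at O1–C8a and C4–C4a: an aryne of ring A (C4a≡C8a, from 2-silylaryl triflate 11) plus the (S)-β-oxido Weinreb amide 23 (O1–C2–C3–C4, which already carries ring B, pyran ring D and the C2 stereocenter).
3. Enabling feature: O1 and the C4 carbonyl sit on the adjacent ring-A carbons C8a and C4a and are 1,3-related through C2–C3, so ring C is the [4+2] adduct of an aryne with a β-oxido carbonyl unit. A temporary chlorine at C5 polarises the aryne so that oxygen adds at C8a, next to the prenyl-bearing C8.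
4. 11 comes from 5-chlororesorcinol (ortho-metalation/prenylation between the two oxygens, then a desymmetrising retro-Brook shift and triflation). 23 comes from resorcinol (chromanone, chromene, ortho-formylation, aldol, oxidation, asymmetric transfer hydrogenation).
5. Ring order: ring D on ring B (steps 7–8), ring A aryne precursor (steps 1–6), ring C last (step 14).

Key step: step 14

Remark: the target SMILES encodes the (2S)-flavanone (O1 > C1' > C3 > H); the facial sense of step 13 is assigned by analogy with aryl alkyl ketones.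

**Route**

Step 1
Reactants: 1 5-chlororesorcinol
Product: 2 1-chloro-3,5-bis(methoxymethoxy)benzene
Conditions: MOMCl, iPr2NEt, CH2Cl2, 0 °C → rt
Reagents that add atoms: chloromethyl methyl ether, COCCl
Why: Double Williamson-type O-alkylation of the phenols installs the two acetal directing groups for the metalation in step 2 and should be clean on this unhindered resorcinol.

Step 2
Reactants: 2 1-chloro-3,5-bis(methoxymethoxy)benzene; 3 prenyl bromide
Product: 5 5-chloro-1,3-bis(methoxymethoxy)-2-(3-methylbut-2-en-1-yl)benzene, via aryllithium 4 (not isolated)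
Conditions: n-BuLi, THF, −20 °C; then CuBr·SMe2 (10 mol%), 3, −78 → 0 °C
Reagents that add atoms: none
Why: Directed ortho-metalation should occur at the carbon flanked by both OMOM groups (cooperative chelation, no ortho leaving group), and copper-catalysed SN2 allylation of aryllithium 4 with the primary bromide then gives the linear prenyl arene.

Step 3
Reactants: 5 5-chloro-1,3-bis(methoxymethoxy)-2-(3-methylbut-2-en-1-yl)benzene
Product: 6 5-chloro-2-(3-methylbut-2-en-1-yl)benzene-1,3-diol
Conditions: HCl (3 M aq.), MeOH, 40 °C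
Reagents that add atoms: none
Why: Acid-catalysed transacetalisation to methanol (MOM cleavage) frees both phenols, and dilute acid at mild temperature should spare the prenyl alkene from hydroalkoxylation by the neighbouring phenol.

Step 4
Reactants: 6 5-chloro-2-(3-methylbut-2-en-1-yl)benzene-1,3-diol
Product: 7 5-chloro-2-(3-methylbut-2-en-1-yl)-1,3-bis(trimethylsilyloxy)benzene
Conditions: (Me3Si)2NH, Me3SiCl (cat.), THF, 65 °C; volatiles removed
Reagents that add atoms: hexamethyldisilazane, C[Si](C)(C)N[Si](C)(C)C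
Why: O-silylation of both phenols by the silazane, driven by loss of ammonia, gives the symmetric bis(silyl ether) that the silyl migration of step 5 requires.

Step 5
Reactants: 7 5-chloro-2-(3-methylbut-2-en-1-yl)-1,3-bis(trimethylsilyloxy)benzene
Product: 10 3-chloro-5-hydroxy-6-(3-methylbut-2-en-1-yl)-2-(trimethylsilyl)phenyl trifluoromethanesulfonate, via lithium phenolate 8 (not isolated), via silyl ether triflate 9 (not isolated)
Conditions: lithium 2,2,6,6-tetramethylpiperidide, THF, −78 → −40 °C; Tf2O, −78 °C; aq. NaHCO3, then dilute citric acid work-up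
Reagents that add atoms: trifluoromethanesulfonic anhydride, O=S(=O)(OS(=O)(=O)C(F)(F)F)C(F)(F)F
Why: Ortho-lithiation between Cl and OSiMe3 (both such sites are equivalent and the carbon between the oxygens is blocked by prenyl) triggers a retro-Brook 1,3-O→C silyl shift to phenolate 8, whose charge suppresses a second metalation so that the diol is desymmetrised, and O-triflation followed by hydrolysis of the remaining labile aryl silyl ether on work-up gives the 2-silylaryl triflate with a free phenol.

Step 6
Reactants: 10 3-chloro-5-hydroxy-6-(3-methylbut-2-en-1-yl)-2-(trimethylsilyl)phenyl trifluoromethanesulfonate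
Product: 11 3-chloro-6-(3-methylbut-2-en-1-yl)-5-(prop-2-en-1-yloxy)-2-(trimethylsilyl)phenyl trifluoromethanesulfonate
Conditions: allyl bromide, K2CO3, acetone, rt
Reagents that add atoms: allyl bromide, C=CCBr
Why: Williamson etherification under mild carbonate conditions, which the aryl triflate and the C–Si bond tolerate, installs an allyl ether that is inert to fluoride and base in step 14 and is removed by palladium in step 15.

Step 7
Reactants: 12 resorcinol; 13 3,3-dimethylacrylic acid
Product: 14 7-hydroxy-2,2-dimethylchroman-4-one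
Conditions: MeSO3H, P2O5, 70 °C
Reagents that add atoms: none
Why: Friedel–Crafts acylation of resorcinol para to one hydroxyl followed by oxa-Michael closure of the ortho hydroxyl onto the enone builds the dimethylpyranone ring D on ring B in one pot, with the regiochemistry fixed by the 1,3-dioxygenation.

Step 8
Reactants: 14 7-hydroxy-2,2-dimethylchroman-4-one
Product: 16 2,2-dimethyl-2H-chromen-7-ol, via chromanol 15 (not isolated)
Conditions: NaBH4, MeOH/THF, 0 °C → rt; then p-TsOH·H2O (cat.), THF, 50 °C
Reagents that add atoms: none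
Why: Hydride reduction of the ketone and acid-catalysed dehydration of the para-hydroxybenzylic alcohol 15 give the 2H-chromene, the racemic carbinol centre being destroyed again.

Step 9
Reactants: 16 2,2-dimethyl-2H-chromen-7-ol
Product: 17 7-hydroxy-2,2-dimethyl-2H-chromene-6-carbaldehyde
Conditions: MgCl2, Et3N, (CH2O)n, MeCN, 80 °C
Reagents that add atoms: paraformaldehyde (as formaldehyde), C=O
Why: Magnesium-phenolate-directed ortho-formylation (Casnati–Skattebøl reaction) should take place at C6, which is ortho to the hydroxyl, para to the pyran oxygen and unhindered, rather than at C8 between the two oxygens.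

Step 10
Reactants: 17 7-hydroxy-2,2-dimethyl-2H-chromene-6-carbaldehyde
Product: 18 2,2-dimethyl-7-(prop-2-en-1-yloxy)-2H-chromene-6-carbaldehyde
Conditions: allyl bromide, K2CO3, DMF, 50 °C
Reagents that add atoms: allyl bromide, C=CCBr
Why: Williamson etherification of the chelated phenol masks it as an allyl ether that survives enolate, oxidation, hydride and fluoride conditions and is removed together with the ring-A allyl ether in step 15.

Step 11
Reactants: 18 2,2-dimethyl-7-(prop-2-en-1-yloxy)-2H-chromene-6-carbaldehyde; 19 N-methoxy-N-methylacetamide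
Product: 21 rac-3-[2,2-dimethyl-7-(prop-2-en-1-yloxy)-2H-chromen-6-yl]-3-hydroxy-N-methoxy-N-methylpropanamide, via lithium enolate 20 (not isolated)
Conditions: LiN(iPr)2, 19, THF, −78 °C; then 18, −78 °C; AcOH quench
Reagents that add atoms: none
Why: Aldol addition of the pre-formed lithium amide enolate 20 to the non-enolisable aldehyde gives the β-hydroxy Weinreb amide as a racemate, the stereocenter being corrected in steps 12 and 13.

Step 12
Reactants: 21 rac-3-[2,2-dimethyl-7-(prop-2-en-1-yloxy)-2H-chromen-6-yl]-3-hydroxy-N-methoxy-N-methylpropanamide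
Product: 22 3-[2,2-dimethyl-7-(prop-2-en-1-yloxy)-2H-chromen-6-yl]-N-methoxy-N-methyl-3-oxopropanamide
Conditions: Dess–Martin periodinane, CH2Cl2, 0 °C → rt
Reagents that add atoms: none
Why: Dess–Martin oxidation of the benzylic secondary alcohol under near-neutral conditions gives the β-keto amide without touching the chromene alkene or the allyl ether.

Step 13
Reactants: 22 3-[2,2-dimethyl-7-(prop-2-en-1-yloxy)-2H-chromen-6-yl]-N-methoxy-N-methyl-3-oxopropanamide
Product: 23 (3S)-3-[2,2-dimethyl-7-(prop-2-en-1-yloxy)-2H-chromen-6-yl]-3-hydroxy-N-methoxy-N-methylpropanamide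
Conditions: RuCl[(S,S)-TsDPEN](p-cymene) (1 mol%), HCO2Na, DMF/H2O, 40 °C
Reagents that add atoms: none
Why: Asymmetric transfer hydrogenation of the aryl ketone by the chiral ruthenium hydride sets the carbinol stereocenter (the future C2) by catalyst control, the (S,S)-ligand being expected to give the (S)-alcohol by analogy with aryl alkyl ketones, and the neutral formate medium avoids ionisation of the electron-rich benzylic alcohol.

Step 14
Reactants: 23 (3S)-3-[2,2-dimethyl-7-(prop-2-en-1-yloxy)-2H-chromen-6-yl]-3-hydroxy-N-methoxy-N-methylpropanamide; 11 3-chloro-6-(3-methylbut-2-en-1-yl)-5-(prop-2-en-1-yloxy)-2-(trimethylsilyl)phenyl trifluoromethanesulfonate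
Product: 27 (2S)-5-chloro-2-[2,2-dimethyl-7-(prop-2-en-1-yloxy)-2H-chromen-6-yl]-8-(3-methylbut-2-en-1-yl)-7-(prop-2-en-1-yloxy)chroman-4-one, via potassium alkoxide 24 (not isolated), via aryne 25 (not isolated), via tetrahedral adduct 26 (not isolated)
Conditions: KH (1.05 equiv), THF, 0 °C; then KF, 18-crown-6 and 11 (1.3 equiv, slow addition), THF, 0 °C → rt; AcOH, −20 °C, then H2O
Reagents that add atoms: none
Why: Proposed new method: fluoride desilylates 11 with loss of triflate to give aryne 25, the pre-formed alkoxide 24 adds through oxygen to the aryne carbon remote from chlorine (the future C8a), and the aryl anion so formed at the future C4a attacks the neighbouring Weinreb amide carbonyl to give tetrahedral adduct 26, which releases the ketone only on the acidic quench, so that no enolisable flavanone meets base and no alkoxide leaving group is set free. The closest known reaction type is the fluoride-induced aryne annulation of salicylate esters to xanthones (O-arylation, then intramolecular acyl capture of the aryl anion), together with aryne insertion into the N–C(O) bond of β-lactams; new here are the aliphatic secondary alkoxide as nucleophile and the Weinreb amide as internal acyl acceptor. Ring C closes as a formal [4+2] annulation, by an intermolecular C–O bond formation (O1–C8a) followed by a 6-exo-trig addition of the aryl anion to the amide carbonyl (C4–C4a). No stereocenter is created: C2 is carried over from 23 with retention because none of its bonds is broken, and the transient configuration at C4 of 26 is lost on collapse to the ketone. The step needs O-addition at the aryne carbon next to the prenyl-bearing carbon, and this is secured by the temporary chlorine at C5, whose inductive pull distorts the aryne so that nucleophiles add at the distal carbon and the charge develops next to C–Cl, a bias expected to override the modest steric demand of the prenyl group; it also needs O-arylation and acyl capture to beat ene reaction with the alkenes and protonation of the aryl anion, which the stoichiometric alkoxide and the absence of any O–H donor provide.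

Step 15
Reactants: 27 (2S)-5-chloro-2-[2,2-dimethyl-7-(prop-2-en-1-yloxy)-2H-chromen-6-yl]-8-(3-methylbut-2-en-1-yl)-7-(prop-2-en-1-yloxy)chroman-4-one
Product: 28 (2S)-7-hydroxy-2-(7-hydroxy-2,2-dimethyl-2H-chromen-6-yl)-8-(3-methylbut-2-en-1-yl)chroman-4-one
Conditions: Pd(OAc)2 (5 mol%), XPhos (10 mol%), HCO2H, Et3N, DMF, 60 °C
Reagents that add atoms: none
Why: Zerovalent palladium formed in situ ionises both allyl aryl ethers (Tsuji–Trost deallylation with formate as hydride donor, giving propene) and inserts into the C5–Cl bond activated by the ortho carbonyl, formate then reduces the arylpalladium chloride to C–H (catalytic hydrodechlorination), and the buffered medium should leave the C2 stereocenter and the two alkenes untouched.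

**Compound list**
1 | 5-chlororesorcinol (5-chlorobenzene-1,3-diol) | Oc1cc(O)cc(Cl)c1 | starting material
2 | 1-chloro-3,5-bis(methoxymethoxy)benzene | COCOc1cc(Cl)cc(OCOC)c1 | intermediate
3 | prenyl bromide (1-bromo-3-methylbut-2-ene) | CC(C)=CCBr | starting material
4 | [4-chloro-2,6-bis(methoxymethoxy)phenyl]lithium | [Li]c1c(OCOC)cc(Cl)cc1OCOC | intermediate (not isolated)
5 | 5-chloro-1,3-bis(methoxymethoxy)-2-(3-methylbut-2-en-1-yl)benzene | CC(C)=CCc1c(OCOC)cc(Cl)cc1OCOC | intermediate
6 | 5-chloro-2-(3-methylbut-2-en-1-yl)benzene-1,3-diol | CC(C)=CCc1c(O)cc(Cl)cc1O | intermediate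
7 | 5-chloro-2-(3-methylbut-2-en-1-yl)-1,3-bis(trimethylsilyloxy)benzene | CC(C)=CCc1c(O[Si](C)(C)C)cc(Cl)cc1O[Si](C)(C)C | intermediate
8 | lithium 3-chloro-6-(3-methylbut-2-en-1-yl)-2-(trimethylsilyl)-5-(trimethylsilyloxy)phenolate | CC(C)=CCc1c(O[Si](C)(C)C)cc(Cl)c([Si](C)(C)C)c1[O-].[Li+] | intermediate (not isolated)
9 | 3-chloro-6-(3-methylbut-2-en-1-yl)-2-(trimethylsilyl)-5-(trimethylsilyloxy)phenyl trifluoromethanesulfonate | CC(C)=CCc1c(O[Si](C)(C)C)cc(Cl)c([Si](C)(C)C)c1OS(=O)(=O)C(F)(F)F | intermediate (not isolated)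
10 | 3-chloro-5-hydroxy-6-(3-methylbut-2-en-1-yl)-2-(trimethylsilyl)phenyl trifluoromethanesulfonate | CC(C)=CCc1c(O)cc(Cl)c([Si](C)(C)C)c1OS(=O)(=O)C(F)(F)F | intermediate
11 | 3-chloro-6-(3-methylbut-2-en-1-yl)-5-(prop-2-en-1-yloxy)-2-(trimethylsilyl)phenyl trifluoromethanesulfonate | CC(C)=CCc1c(OCC=C)cc(Cl)c([Si](C)(C)C)c1OS(=O)(=O)C(F)(F)F | intermediate
12 | resorcinol | Oc1cccc(O)c1 | starting material
13 | 3,3-dimethylacrylic acid (3-methylbut-2-enoic acid) | CC(C)=CC(=O)O | starting material
14 | 7-hydroxy-2,2-dimethylchroman-4-one | CC1(C)CC(=O)c2ccc(O)cc2O1 | intermediate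
15 | rac-2,2-dimethylchromane-4,7-diol | CC1(C)CC(O)c2ccc(O)cc2O1 | intermediate (not isolated)
16 | 2,2-dimethyl-2H-chromen-7-ol | Oc1ccc2c(c1)OC(C)(C)C=C2 | intermediate
17 | 7-hydroxy-2,2-dimethyl-2H-chromene-6-carbaldehyde | O=Cc1cc2c(cc1O)OC(C)(C)C=C2 | intermediate
18 | 2,2-dimethyl-7-(prop-2-en-1-yloxy)-2H-chromene-6-carbaldehyde | O=Cc1cc2c(cc1OCC=C)OC(C)(C)C=C2 | intermediate
19 | N-methoxy-N-methylacetamide | CC(=O)N(C)OC | starting material
20 | lithium 1-[methoxy(methyl)amino]ethen-1-olate (lithium enolate of 19) | [Li+].C=C([O-])N(C)OC | intermediate (not isolated)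
21 | rac-3-[2,2-dimethyl-7-(prop-2-en-1-yloxy)-2H-chromen-6-yl]-3-hydroxy-N-methoxy-N-methylpropanamide | CON(C)C(=O)CC(O)c1cc2c(cc1OCC=C)OC(C)(C)C=C2 | intermediate
22 | 3-[2,2-dimethyl-7-(prop-2-en-1-yloxy)-2H-chromen-6-yl]-N-methoxy-N-methyl-3-oxopropanamide | CON(C)C(=O)CC(=O)c1cc2c(cc1OCC=C)OC(C)(C)C=C2 | intermediate
23 | (3S)-3-[2,2-dimethyl-7-(prop-2-en-1-yloxy)-2H-chromen-6-yl]-3-hydroxy-N-methoxy-N-methylpropanamide | CON(C)C(=O)C[C@H](O)c1cc2c(cc1OCC=C)OC(C)(C)C=C2 | intermediate
24 | potassium (1S)-1-[2,2-dimethyl-7-(prop-2-en-1-yloxy)-2H-chromen-6-yl]-3-[methoxy(methyl)amino]-3-oxopropan-1-olate | CON(C)C(=O)C[C@H]([O-])c1cc2c(cc1OCC=C)OC(C)(C)C=C2.[K+] | intermediate (not isolated)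
25 | 3-chloro-6-(3-methylbut-2-en-1-yl)-5-(prop-2-en-1-yloxy)-1,2-didehydrobenzene (aryne) | CC(C)=CCC1=C(OCC=C)C=C(Cl)C#C1 | intermediate (not isolated)
26 | potassium (2S)-5-chloro-2-[2,2-dimethyl-7-(prop-2-en-1-yloxy)-2H-chromen-6-yl]-4-[methoxy(methyl)amino]-8-(3-methylbut-2-en-1-yl)-7-(prop-2-en-1-yloxy)chroman-4-olate (both C4 epimers) | C=CCOc1cc(Cl)c2c(c1CC=C(C)C)O[C@H](c1cc3c(cc1OCC=C)OC(C)(C)C=C3)CC2([O-])N(C)OC.[K+] | intermediate (not isolated)
27 | (2S)-5-chloro-2-[2,2-dimethyl-7-(prop-2-en-1-yloxy)-2H-chromen-6-yl]-8-(3-methylbut-2-en-1-yl)-7-(prop-2-en-1-yloxy)chroman-4-one | C=CCOc1cc(Cl)c2c(c1CC=C(C)C)O[C@H](c1cc3c(cc1OCC=C)OC(C)(C)C=C3)CC2=O | intermediate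
28 | (2S)-7-hydroxy-2-(7-hydroxy-2,2-dimethyl-2H-chromen-6-yl)-8-(3-methylbut-2-en-1-yl)chroman-4-one | CC(C)=CCc1c(O)ccc2c1O[C@H](c1cc3c(cc1O)OC(C)(C)C=C3)CC2=O | target

**Summary**
Total step count: 15. Longest linear sequence: 9 steps (12 and 13 to 28, steps 7–15); the ring-A branch runs 8 steps (steps 1–6, 14, 15).

Steps most likely to fail:

1. Step 14 (proposed new method). The aryl anion may be protonated or may expel chloride before it reaches the amide carbonyl, the alkoxide may fragment by retro-aldol cleavage or attack the sulfonyl sulfur of 11 instead of the aryne, or the regioselectivity may erode at the prenyl-flanked carbon. The fallback uses known chemistry and avoids the aryne; it sets out from 5, 19 and 18 and comes back to the route at 28. Ortho-lithiation of 5 between OMOM and Cl (s-BuLi, TMEDA, THF, −78 °C) and acylation with 19 should give 1-[6-chloro-2,4-bis(methoxymethoxy)-3-(3-methylbut-2-en-1-yl)phenyl]ethan-1-one F1. Claisen–Schmidt condensation of F1 with 18 (KOH, EtOH) should give the bis-MOM chalcone (2E)-1-[6-chloro-2,4-bis(methoxymethoxy)-3-(3-methylbut-2-en-1-yl)phenyl]-3-[2,2-dimethyl-7-(prop-2-en-1-yloxy)-2H-chromen-6-yl]prop-2-en-1-one F2. HCl in MeOH removes both MOM groups from F2 to give the dihydroxychalcone (2E)-1-[6-chloro-2,4-dihydroxy-3-(3-methylbut-2-en-1-yl)phenyl]-3-[2,2-dimethyl-7-(prop-2-en-1-yloxy)-2H-chromen-6-yl]prop-2-en-1-one F3. NaOAc in refluxing EtOH closes ring C of F3 by oxa-Michael addition of the only hydroxyl ortho to the ketone, giving the racemic flavanone rac-5-chloro-2-[2,2-dimethyl-7-(prop-2-en-1-yloxy)-2H-chromen-6-yl]-7-hydroxy-8-(3-methylbut-2-en-1-yl)chroman-4-one F4. Preparative chromatography of F4 on a chiral stationary phase gives the (2S)-enantiomer (2S)-5-chloro-2-[2,2-dimethyl-7-(prop-2-en-1-yloxy)-2H-chromen-6-yl]-7-hydroxy-8-(3-methylbut-2-en-1-yl)chroman-4-one F5, while the (2R)-enantiomer (2R)-5-chloro-2-[2,2-dimethyl-7-(prop-2-en-1-yloxy)-2H-chromen-6-yl]-7-hydroxy-8-(3-methylbut-2-en-1-yl)chroman-4-one F6 is re-equilibrated through the chalcone with NaOAc and recycled. F5 is converted into 28 under the conditions of step 15.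

2. Step 5. Deprotonation may occur at the benzylic/allylic CH2 of the prenyl group instead of the ring, or the silyl shift may be incomplete. The fallback fixes the metalation site with a halogen; it sets out from 6 and comes back at 10. Bromination of 6 with NBS (CH2Cl2, −78 °C; only the two equivalent ring positions are free, and the electron-rich resorcinol ring is expected to react faster than the trisubstituted alkene at this temperature) should give 4-bromo-5-chloro-2-(3-methylbut-2-en-1-yl)benzene-1,3-diol F7. Silylation of F7 with hexamethyldisilazane gives the bis(trimethylsilyl) ether 1-bromo-6-chloro-3-(3-methylbut-2-en-1-yl)-2,4-bis(trimethylsilyloxy)benzene F8. Bromine–lithium exchange on F8 (n-BuLi, THF, −78 °C) then leads through the same retro-Brook shift to 8, and Tf2O with aqueous work-up gives 10.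

3. Step 15. Palladium hydride may isomerise or reduce the alkenes, the C–Cl reduction may stall once the phenols are free, or the flavanone may ring-open and racemise. The fallback uncouples the two events and removes chlorine by a radical pathway; it sets out from 27 and comes back at 28. Deallylation of 27 with Pd(PPh3)4 and morpholine (THF, rt) should give (2S)-5-chloro-7-hydroxy-2-(7-hydroxy-2,2-dimethyl-2H-chromen-6-yl)-8-(3-methylbut-2-en-1-yl)chroman-4-one F9. Metal-free photoredox hydrodechlorination of F9 (10-phenylphenothiazine, Bu3N, HCO2H, MeCN, 380 nm) then gives 28.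

**Further compounds**
F1 | step 14 | 1-[6-chloro-2,4-bis(methoxymethoxy)-3-(3-methylbut-2-en-1-yl)phenyl]ethan-1-one | CC(=O)c1c(Cl)cc(OCOC)c(CC=C(C)C)c1OCOC
F2 | step 14 | (2E)-1-[6-chloro-2,4-bis(methoxymethoxy)-3-(3-methylbut-2-en-1-yl)phenyl]-3-[2,2-dimethyl-7-(prop-2-en-1-yloxy)-2H-chromen-6-yl]prop-2-en-1-one | COCOc1cc(Cl)c(C(=O)/C=C/c2cc3c(cc2OCC=C)OC(C)(C)C=C3)c(OCOC)c1CC=C(C)C
F3 | step 14 | (2E)-1-[6-chloro-2,4-dihydroxy-3-(3-methylbut-2-en-1-yl)phenyl]-3-[2,2-dimethyl-7-(prop-2-en-1-yloxy)-2H-chromen-6-yl]prop-2-en-1-one | Oc1cc(Cl)c(C(=O)/C=C/c2cc3c(cc2OCC=C)OC(C)(C)C=C3)c(O)c1CC=C(C)C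
F4 | step 14 | rac-5-chloro-2-[2,2-dimethyl-7-(prop-2-en-1-yloxy)-2H-chromen-6-yl]-7-hydroxy-8-(3-methylbut-2-en-1-yl)chroman-4-one | CC(C)=CCc1c(O)cc(Cl)c2c1OC(c1cc3c(cc1OCC=C)OC(C)(C)C=C3)CC2=O
F5 | step 14 | (2S)-5-chloro-2-[2,2-dimethyl-7-(prop-2-en-1-yloxy)-2H-chromen-6-yl]-7-hydroxy-8-(3-methylbut-2-en-1-yl)chroman-4-one | CC(C)=CCc1c(O)cc(Cl)c2c1O[C@H](c1cc3c(cc1OCC=C)OC(C)(C)C=C3)CC2=O
F6 | step 14 | (2R)-5-chloro-2-[2,2-dimethyl-7-(prop-2-en-1-yloxy)-2H-chromen-6-yl]-7-hydroxy-8-(3-methylbut-2-en-1-yl)chroman-4-one | CC(C)=CCc1c(O)cc(Cl)c2c1O[C@@H](c1cc3c(cc1OCC=C)OC(C)(C)C=C3)CC2=O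
F7 | step 5 | 4-bromo-5-chloro-2-(3-methylbut-2-en-1-yl)benzene-1,3-diol | CC(C)=CCc1c(O)cc(Cl)c(Br)c1O
F8 | step 5 | 1-bromo-6-chloro-3-(3-methylbut-2-en-1-yl)-2,4-bis(trimethylsilyloxy)benzene | CC(C)=CCc1c(O[Si](C)(C)C)cc(Cl)c(Br)c1O[Si](C)(C)C
F9 | step 15 | (2S)-5-chloro-7-hydroxy-2-(7-hydroxy-2,2-dimethyl-2H-chromen-6-yl)-8-(3-methylbut-2-en-1-yl)chroman-4-one | CC(C)=CCc1c(O)cc(Cl)c2c1O[C@H](c1cc3c(cc1O)OC(C)(C)C=C3)CC2=O
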